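**Plan**

- Numbering: C1 is the quaternary ring carbon carrying OH and the CH2OAc carbon C7, C2 is CH–OAc, C3=C4 is the alkene, C5 and C6 are the CH–OBz carbons (C6 next to C1). β is the ring face that carries the C6 oxygen, α the other.
- Retrosynthesis cuts, in order: C5–O (inverting benzoate displacement of a C5 alcohol cis to C6–O); the C2 and C6 acyl groups; C2–O (oxirane opened by water at allylic C2); both oxirane bonds C1–O and C2–O (epoxidation of a C1=C2/C3=C4 dienol directed by C6–OH); C1–C7 (Stille hydroxymethylation of a vinyl bromide); the two carbinol C–O bonds (enzymatic dihydroxylation of bromobenzene).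
- Forward: the carbocycle is the benzene ring of bromobenzene throughout. C7 is joined in step 3, and the only ring made is the C1/C2 oxirane (closed in step 5, opened in step 7).
- Enabling feature: the C1 hydroxyl is cis to the C6 oxygen, the C2 oxygen is trans to the C1 hydroxyl, and C6–O sits beside the C7-bearing carbon. This is the pattern left when the proximal hydroxyl of a 3-substituted arene cis-dihydrodiol delivers an oxirane to C1=C2 and the oxirane is opened at C2 with inversion.
- Stereochemistry: C6 comes from toluene dioxygenase. C1 and C2 come from the C6–OH-directed epoxidation, with C2 inverted once on opening. C5, cis after the enzymatic step, is turned trans by a Mitsunobu reaction with benzoic acid.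

Key step: step 5

Assumption: the whole-cell oxidation is taken to give diol 2 as a single enantiomer, as is usual for toluene dioxygenase and monohalobenzenes. Intermediates are described by ring face, and their SMILES carry the absolute configuration. TDS = thexyldimethylsilyl = dimethyl(2,3-dimethylbutan-2-yl)silyl.

**Route**

Step 1
Reactants: 1 bromobenzene
Product: 2 (1S,2S)-3-bromocyclohexa-3,5-diene-1,2-diol (route numbering: Br on C1, cis hydroxyls on C5 and C6, both β)
Conditions: E. coli JM109(pDTG601) whole cells (toluene dioxygenase), glucose-fed aerated fermentation, pH 7, 30 °C; EtOAc extraction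
Reagents that add atoms: dioxygen, O=O
Why: Toluene dioxygenase adds both atoms of O2 to one face of the 2,3-bond of a monohalobenzene (enzymatic arene cis-dihydroxylation), which should set C5 and C6 and give the C6 carbinol, next to the bromine-bearing carbon, the configuration the target needs.

Step 2
Reactants: 2 (1S,2S)-3-bromocyclohexa-3,5-diene-1,2-diol
Product: 3 1-bromo-5β-(TDS-oxy)cyclohexa-1,3-dien-6β-ol (C5 silyl ether, C6–OH free)
Conditions: TDSCl (1.1 equiv), imidazole, DMF, −10 °C
Reagents that add atoms: thexyldimethylsilyl chloride, CC(C)C(C)(C)[Si](C)(C)Cl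
Why: The hydroxyl remote from bromine is the less hindered one, so the bulky silyl chloride should take it selectively (regioselective monosilylation of a halodiene diol) and leave the C6 hydroxyl free, with no stereocentre touched.

Step 3
Reactants: 3 1-bromo-5β-(TDS-oxy)cyclohexa-1,3-dien-6β-ol; 4 (tributylstannyl)methanol
Product: 5 1-(hydroxymethyl)-5β-(TDS-oxy)cyclohexa-1,3-dien-6β-ol
Conditions: Pd(PPh3)4 (5 mol %), 4 (1.5 equiv), degassed 1,4-dioxane (dilute), 80 °C
Reagents that add atoms: none
Why: Stille coupling, in which zerovalent palladium inserts into the dienyl C–Br bond, the hydroxymethyl group passes from tin to palladium and reductive elimination forms C1–C7, leaving the diene and both carbinol centres untouched.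

Step 4
Reactants: 5 1-(hydroxymethyl)-5β-(TDS-oxy)cyclohexa-1,3-dien-6β-ol
Product: 6 [6β-hydroxy-5β-(TDS-oxy)cyclohexa-1,3-dien-1-yl]methyl acetate
Conditions: AcCl (1.05 equiv), 2,4,6-collidine, CH2Cl2, −78 °C
Reagents that add atoms: acetyl chloride, CC(=O)Cl
Why: Acetyl chloride with a hindered pyridine base at low temperature discriminates strongly for primary hydroxyls (selective O-acetylation), and the secondary C6 hydroxyl is further crowded by the cis silyl ether, so only O7 should be esterified.

Step 5
Reactants: 6 [6β-hydroxy-5β-(TDS-oxy)cyclohexa-1,3-dien-1-yl]methyl acetate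
Product: 7 [1,2β-epoxy-6β-hydroxy-5β-(TDS-oxy)cyclohex-3-en-1-yl]methyl acetate (oxirane oxygen, C6–OH and C5–OSi all β)
Conditions: VO(acac)2 (5 mol %), t-BuOOH (anhydrous, in decane, 1.3 equiv), CH2Cl2, 0 °C
Reagents that add atoms: tert-butyl hydroperoxide, CC(C)(C)OO
Why: The C6 hydroxyl displaces a ligand on the pentavalent oxovanadium species formed from VO(acac)2 and t-BuOOH, and the metal-bound peroxo oxygen is then handed over within this vanadate ester to the adjacent C1=C2 bond in one concerted step. The closest known reaction type is the hydroxyl-directed epoxidation of cyclic allylic alcohols with VO(acac)2 and t-BuOOH, here applied to a dienol of the arene cis-dihydrodiol family. The oxirane is the only ring closed, and it forms by simultaneous C1–O and C2–O bonding to the single transferred oxygen, a [2+1] addition to the alkene. C1 and C2 are both set by the enzymatically fixed C6 carbinol, because the tethered oxidant can only reach the alkene face on which C6–OH stands, so the oxirane oxygen ends cis to C6–O. Chemoselectivity between the two ring alkenes is required and is secured because C1=C2 is the only alkene allylic to a free hydroxyl and the more substituted one, whereas C3=C4 is merely homoallylic to that hydroxyl and flanked by the bulky silyl ether. Facial selectivity is secured because C6–OH is the sole ligating group (O7 is acetylated), and the anhydrous, near-neutral medium at 0 °C should spare the dienol from dehydration to an arene.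

Step 6
Reactants: 7 [1,2β-epoxy-6β-hydroxy-5β-(TDS-oxy)cyclohex-3-en-1-yl]methyl acetate
Product: 8 [6β-benzoyloxy-1,2β-epoxy-5β-(TDS-oxy)cyclohex-3-en-1-yl]methyl acetate
Conditions: Bz2O (1.5 equiv), Et3N, DMAP (0.2 equiv), CH2Cl2, 0 °C to rt
Reagents that add atoms: benzoic anhydride, O=C(OC(=O)c1ccccc1)c1ccccc1
Why: DMAP-catalysed acyl transfer to the only free hydroxyl under chloride-free, non-acidic conditions should leave the vinyl oxirane intact, and capping C6 now as the benzoate the target carries keeps it out of the later acetylation.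

Step 7
Reactants: 8 [6β-benzoyloxy-1,2β-epoxy-5β-(TDS-oxy)cyclohex-3-en-1-yl]methyl acetate
Product: 9 [6β-benzoyloxy-1β,2α-dihydroxy-5β-(TDS-oxy)cyclohex-3-en-1-yl]methyl acetate
Conditions: HClO4 (aq., 5 mol %), THF–H2O (4:1), 0 °C; NaHCO3 quench
Reagents that add atoms: water, O
Why: In this acid-catalysed hydrolysis of a vinyl oxirane, water should attack the allylic carbon C2 anti to the protonated oxirane oxygen (C1 is quaternary and deactivated by its two acyloxy-bearing neighbours), so C2–O becomes α while C1–OH stays β; if the C7 acetate assists through a six-membered acetoxonium ion it also enters C2 from the α face and hydrolyses to the same C2 configuration, and any acetyl shifted from O7 to O2 is evened out in step 8.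

Step 8
Reactants: 9 [6β-benzoyloxy-1β,2α-dihydroxy-5β-(TDS-oxy)cyclohex-3-en-1-yl]methyl acetate
Product: 10 [2α-acetoxy-6β-benzoyloxy-1β-hydroxy-5β-(TDS-oxy)cyclohex-3-en-1-yl]methyl acetate
Conditions: Ac2O, pyridine, 0 °C to rt (no DMAP)
Reagents that add atoms: acetic anhydride, CC(=O)OC(C)=O
Why: Pyridine-mediated acetylation should esterify the secondary C2 hydroxyl (and any primary C7 hydroxyl exposed by acetyl shift) while the hindered tertiary C1 hydroxyl stays free, with no stereocentre affected.

Step 9
Reactants: 10 [2α-acetoxy-6β-benzoyloxy-1β-hydroxy-5β-(TDS-oxy)cyclohex-3-en-1-yl]methyl acetate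
Product: 11 [2α-acetoxy-6β-benzoyloxy-1β,5β-dihydroxycyclohex-3-en-1-yl]methyl acetate
Conditions: HF·pyridine, pyridine, THF, 0 °C to rt
Reagents that add atoms: none
Why: Fluoride-driven Si–O cleavage (desilylation) in a weakly acidic medium should free the C5 hydroxyl without saponifying the esters and without base-promoted benzoyl migration from O6 to the cis O5.

Step 10
Reactants: 11 [2α-acetoxy-6β-benzoyloxy-1β,5β-dihydroxycyclohex-3-en-1-yl]methyl acetate; 12 benzoic acid
Product: 13 [(1R,2S,5R,6S)-2-acetoxy-5,6-bis(benzoyloxy)-1-hydroxycyclohex-3-en-1-yl]methyl acetate, the target (1β-OH, 2α-OAc, 5α-OBz, 6β-OBz)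
Conditions: PPh3, 12, then DIAD added last (1.5–2 equiv each), THF, 0 °C to rt
Reagents that add atoms: none
Why: In this Mitsunobu reaction the secondary allylic C5 hydroxyl becomes an alkoxyphosphonium leaving group and is displaced by benzoate from the α face with inversion (SN2), making C5–OBz trans to C6–OBz; the tertiary C1 hydroxyl does not react and the cis C6 benzoate cannot participate from the rear.

**Compound list**

1 | bromobenzene | Brc1ccccc1 | starting material
2 | (1S,2S)-3-bromocyclohexa-3,5-diene-1,2-diol | BrC1=CC=C[C@H](O)[C@@H]1O | intermediate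
3 | 1-bromo-5β-(TDS-oxy)cyclohexa-1,3-dien-6β-ol | BrC1=CC=C[C@H](O[Si](C)(C)C(C)(C)C(C)C)[C@@H]1O | intermediate
4 | (tributylstannyl)methanol | CCCC[Sn](CCCC)(CCCC)CO | starting material
5 | 1-(hydroxymethyl)-5β-(TDS-oxy)cyclohexa-1,3-dien-6β-ol | OCC1=CC=C[C@H](O[Si](C)(C)C(C)(C)C(C)C)[C@@H]1O | intermediate
6 | [6β-hydroxy-5β-(TDS-oxy)cyclohexa-1,3-dien-1-yl]methyl acetate | CC(=O)OCC1=CC=C[C@H](O[Si](C)(C)C(C)(C)C(C)C)[C@@H]1O | intermediate
7 | [1,2β-epoxy-6β-hydroxy-5β-(TDS-oxy)cyclohex-3-en-1-yl]methyl acetate | CC(=O)OC[C@@]12O[C@@H]1C=C[C@H](O[Si](C)(C)C(C)(C)C(C)C)[C@@H]2O | intermediate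
8 | [6β-benzoyloxy-1,2β-epoxy-5β-(TDS-oxy)cyclohex-3-en-1-yl]methyl acetate | CC(=O)OC[C@@]12O[C@@H]1C=C[C@H](O[Si](C)(C)C(C)(C)C(C)C)[C@@H]2OC(=O)c3ccccc3 | intermediate
9 | [6β-benzoyloxy-1β,2α-dihydroxy-5β-(TDS-oxy)cyclohex-3-en-1-yl]methyl acetate | CC(=O)OC[C@@]1(O)[C@@H](O)C=C[C@H](O[Si](C)(C)C(C)(C)C(C)C)[C@@H]1OC(=O)c2ccccc2 | intermediate
10 | [2α-acetoxy-6β-benzoyloxy-1β-hydroxy-5β-(TDS-oxy)cyclohex-3-en-1-yl]methyl acetate | CC(=O)OC[C@@]1(O)[C@@H](OC(C)=O)C=C[C@H](O[Si](C)(C)C(C)(C)C(C)C)[C@@H]1OC(=O)c2ccccc2 | intermediate
11 | [2α-acetoxy-6β-benzoyloxy-1β,5β-dihydroxycyclohex-3-en-1-yl]methyl acetate | CC(=O)OC[C@@]1(O)[C@@H](OC(C)=O)C=C[C@H](O)[C@@H]1OC(=O)c2ccccc2 | intermediate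
12 | benzoic acid | OC(=O)c1ccccc1 | starting material
13 | [(1R,2S,5R,6S)-2-acetoxy-5,6-bis(benzoyloxy)-1-hydroxycyclohex-3-en-1-yl]methyl acetate | CC(=O)OC[C@@]1(O)[C@@H](OC(C)=O)C=C[C@@H](OC(=O)c2ccccc2)[C@@H]1OC(=O)c1ccccc1 | target

**Step count and risks**

Total steps: 10. Longest linear sequence: 10 steps (1 → 2 → 3 → 5 → 6 → 7 → 8 → 9 → 10 → 11 → 13); 4 and 12 are purchased.

Steps most likely to fail:

Step 3. At 80 °C the dienol may dimerise by Diels–Alder reaction or lose water to give an arene, and transfer of the hydroxymethyl group from tin may be too slow to compete. The fallback avoids heating altogether and sets out from 3. Deprotonation of the C6 hydroxyl with MeLi (1 equiv) and bromine–lithium exchange with t-BuLi (2 equiv) in THF at −78 °C, followed by a DMF quench, should give 6β-hydroxy-5β-(TDS-oxy)cyclohexa-1,3-diene-1-carbaldehyde F1. This is reduced at once at the carbonyl under Luche conditions (NaBH4, CeCl3·7H2O, MeOH, −78 °C), and the route is rejoined at 5.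

Step 7. Water may enter at C4 in a conjugate (1,4) opening, the C7 acetate may participate at the quaternary C1 and erode its configuration, or the silyl ether may be cleaved by the acid. The fallback sets out from 7, where the C6 hydroxyl is still free, and uses it a second time as the control element. Ti(OiPr)4 (1.5 equiv) and acetic acid in CH2Cl2 at rt should bind the C6 alkoxide and the oxirane oxygen to the metal and guide acetate to the distal oxirane carbon C2 from the α face. This gives [2α-acetoxy-1β,6β-dihydroxy-5β-(TDS-oxy)cyclohex-3-en-1-yl]methyl acetate F2. Benzoylation of its secondary C6 hydroxyl (Bz2O, Et3N, DMAP, CH2Cl2), with the tertiary hydroxyl left alone, rejoins the route at 10, bypassing 8 and 9.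

Step 10. The alkoxyphosphonium ion may eliminate, benzoate may enter at C3 with allylic transposition, or the C6 benzoyl group may migrate to O5 before activation so that no inversion takes place. The fallback separates activation from displacement and sets out from 11. Mesylation of the C5 hydroxyl (MsCl, Et3N, CH2Cl2, −20 °C) should give [2α-acetoxy-6β-benzoyloxy-1β-hydroxy-5β-(methanesulfonyloxy)cyclohex-3-en-1-yl]methyl acetate F3. Displacement with commercial potassium benzoate and 18-crown-6 in toluene at 50 °C, a direct SN2 reaction in a poorly ionising medium, should then invert C5 and arrive at 13.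

**Further compounds**

F1 | step 3 | 6β-hydroxy-5β-(TDS-oxy)cyclohexa-1,3-diene-1-carbaldehyde | O=CC1=CC=C[C@H](O[Si](C)(C)C(C)(C)C(C)C)[C@@H]1O
F2 | step 7 | [2α-acetoxy-1β,6β-dihydroxy-5β-(TDS-oxy)cyclohex-3-en-1-yl]methyl acetate | CC(=O)OC[C@@]1(O)[C@@H](OC(C)=O)C=C[C@H](O[Si](C)(C)C(C)(C)C(C)C)[C@@H]1O
F3 | step 10 | [2α-acetoxy-6β-benzoyloxy-1β-hydroxy-5β-(methanesulfonyloxy)cyclohex-3-en-1-yl]methyl acetate | CC(=O)OC[C@@]1(O)[C@@H](OC(C)=O)C=C[C@H](OS(C)(=O)=O)[C@@H]1OC(=O)c2ccccc2
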